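(The runs stem from a simulated flask with constants of no real substance.)

The flask holds 0.400 M of substrate, both hands together, and 0.800 M of partner. If one partner serves one substrate, that is 2.00 equivalents, so partner looks ample at the start. The beta run is this very flask, followed so far, and the epsilon run differs from it by being cooler.

all flasks: left-handed substrate 0.20 M; right-handed substrate 0.20 M; racemization catalyst 0.30 mM; precatalyst 0.40 mM; impurity 0.11 mM
- beta: partner 0.80 M; temperature 60 °C; the very flask that is asked about, followed so far
- epsilon: partner 0.80 M; temperature 55 °C; run made earlier
- flask: partner 0.800 M; temperature 60 °C; time 4.0 d

- beta (time / h: left-handed product / %, left-handed substrate / %): 8.00: 49, 15; 12.0: 49, 12; 20.0: 54, 12; 40.0: 54, 11; 60.0: 54, 10; 96.0: 51, 9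
- epsilon (time / h: left-handed product / %, left-handed substrate / %): 8.00: 46, 14; 12.0: 49, 11; 20.0: 57, 9; 40.0: 59, 5; 60.0: 57, 7; 96.0: 60, 6

(readings scatter by 1.5 percentage points)

- red: at 4.0 d add partner, 50.0 % of the amount charged, then wait 8.0 d
- violet: at 4.0 d raise the temperature by 15 K, then wait 8.0 d
- ochre: change nothing and wait 8.0 d more
- grey: at 4.0 d take out 90 % of the left-handed product then present, then wait 8.0 d
- blue: at 4.0 d add racemization catalyst, 100 % of the amount charged, then wait 8.0 d

- free catalyst is single-handed; left-handed substrate and right-handed substrate are mirror images of each other, charged as a racemate, each of them at the stated concentration
- left-handed product taken out counts as made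
- "the catalyst" is free catalyst with its forms; racemization catalyst is a second catalyst
- additions bring no volume worth counting

* left-handed product, in percent of the left-handed substrate and right-handed substrate together first charged, at 4.0 d
* the option that brings most further left-handed product ("none" if no option brings more than 2 percentage points) (red / violet / ochre / grey / blue / none)
* left-handed product present, with what was taken out counted in, in percent of the left-handed substrate and right-handed substrate together first charged, after violet
* left-handed product present, with what was taken out counted in, in percent of the left-handed substrate and right-handed substrate together first charged, after ochre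

I read the beta table from its top row. At 8.00 h, product and left-handed substrate add up to 64.0 %, more than the left-handed half of the charge. So right-handed substrate is reaching the left-handed side by racemization, and I take the two substrates as equal in amount.

From 20.0 h on, the last 4 rows stall. Product averages 53.2 %, and left-handed substrate drifts from 12 % to 9 % against a scatter of 1.5 percentage points. Counting its mirror image, those rows give a conversion of 79.0 %. Product makes up 67.4 % of that, and I read the rest as right-handed product.

My working guess is that the stop is a partner stop, which makes partner the limiting reagent in practice. A dying free catalyst is the other reading of these rows, but I commit to the partner stop as my guess. So I define the useful share of partner, u, as the part of the charged partner that ends up in converted substrate: 39.5 %. The same rows of the epsilon table give 43.2 %, larger than in the beta run.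

So I expect 53.2 % now and no gain above 2 points from violet, ochre, grey or blue, none of which brings partner. Red adds 0.400 M of partner, and at share u that carries 0.158 M, more than the 0.0840 M of substrate remaining. I therefore reckon a gain of 14 points from red, and I take that estimate as high, since u was read from a flask that started at 0.400 M of substrate, more than that remainder.

The forecast gives 53.5 % now, 55 % after violet and 55.5 % after ochre, and names blue, holding that “Supply of left-handed substrate is the main limit”.

The flask gives 53.3 %. The best option is red, with 10 points further, and violet and ochre both end at 53.3 %.

    partner + free catalyst + right-handed substrate → free catalyst + right-handed product (k = 0.310 /M²/s, Ea = 42.0 kJ/mol)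
    left-handed substrate + racemization catalyst ⇌ right-handed substrate + racemization catalyst, rate k2*[racemization catalyst]*[left-handed substrate] forward; the back reaction follows from the equilibrium constant (k = 3.00 /M/s, Ea = 47.0 kJ/mol)
    partner → decomposed reagent (k = 4.00 × 10⁻⁵ /s, Ea = 111 kJ/mol)
    partner + free catalyst + left-handed substrate → free catalyst + left-handed product (k = 0.630 /M²/s, Ea = 48.0 kJ/mol)
    racemization catalyst + impurity → spent catalyst (k = 13.0 /M/s, Ea = 54.0 kJ/mol)
    precatalyst → free catalyst (k = 1.80 × 10⁻⁴ /s, Ea = 105 kJ/mol)
    (constants at 60 °C)

In the flask, partner stands at 0 % of its charge by 48.0 h, and the two products at 96.0 h make u 40.2 %. The neighbour flask is charged with 0.48 M of partner. At the beta run's u that carries 0.190 M, which is a conversion of 47.4 %, and at share 67.4 % it gives 31.9 % left-handed product. The neighbour flask gives 37.6 % left-handed product and 18.8 % right-handed product at 96.0 h, with partner at 0 % of its charge, so its own u is 46.9 %.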